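**Retrosynthetic overview**
- The target is the 7-O-MOM ether of itself, unmasked last; ring D (the dimethylpyran) is the last ring formed, by aromatic propargyl Claisen rearrangement and oxa-6π closure of a 4'-O-(1,1-dimethylpropargyl) ether, C5' being the only free ortho position.
- Ring C (the pyranone) comes from a 2'-hydroxychalcone by Tl(NO3)3 oxidative 1,2-aryl shift and acid ring closure; this is done before ring D exists, because a chromene olefin would not survive trivalent thallium.
- Key C–C bond: Claisen–Schmidt aldol condensation of 2-hydroxy-4-(methoxymethoxy)acetophenone (ring A) with 4-(benzyloxy)-3-methoxybenzaldehyde (ring B).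
- Rings A and B are bought (2,4-dihydroxyacetophenone, O-benzylvanillin); ring order is C, then D.
- Protecting groups: acid-labile MOM on the 7-oxygen, benzyl on the 4'-oxygen (hydrogenolysed before any olefin of ring D is present).

Assumption: the target has no stereocentre and is achiral, so "single enantiomer" needs no stereocontrol; the compound is made exactly as drawn.

**Step 1**
Reactants: 1 1-(2,4-dihydroxyphenyl)ethan-1-one
Product: 2 1-[2-hydroxy-4-(methoxymethoxy)phenyl]ethan-1-one
Conditions: MOMCl (1.1 equiv), K2CO3, acetone, 0 °C to rt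
Reagents that add atoms: chloromethyl methyl ether (MOMCl), COCCl
Why: Williamson-type O-alkylation goes selectively at the 4-OH because the 2-OH is held in a hydrogen bond to the acetyl carbonyl and is far less nucleophilic under weak base.

**Step 2**
Reactants: 2 1-[2-hydroxy-4-(methoxymethoxy)phenyl]ethan-1-one; 3 4-(benzyloxy)-3-methoxybenzaldehyde
Product: 5 (E)-3-[4-(benzyloxy)-3-methoxyphenyl]-1-[2-hydroxy-4-(methoxymethoxy)phenyl]prop-2-en-1-one, via β-hydroxy ketone 4 (not isolated)
Conditions: KOH (50% aq), EtOH, rt, 36 h; then cold dilute AcOH to pH 6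
Reagents that add atoms: none
Why: In this Claisen–Schmidt (crossed aldol) condensation the methyl ketone enolate adds to the non-enolisable aldehyde and E1cB dehydration of aldol 4 gives the conjugated E-enone, which removes the transient stereocentre of 4 and joins the ring A and ring B fragments.

**Step 3**
Reactants: 5 (E)-3-[4-(benzyloxy)-3-methoxyphenyl]-1-[2-hydroxy-4-(methoxymethoxy)phenyl]prop-2-en-1-one
Product: 7 3-[4-(benzyloxy)-3-methoxyphenyl]-7-hydroxy-4H-chromen-4-one, via dimethyl acetal 6 (not isolated)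
Conditions: Tl(NO3)3·3H2O (1.2 equiv), MeOH–HC(OMe)3 1:1, rt, 16 h; filter; then 10% aq HCl, MeOH, reflux, 3 h
Reagents that add atoms: methanol, CO (its two methoxy groups are carried by 6 only and leave again on ring closure)
Why: In this oxidative rearrangement of a chalcone, oxythallation of the enone in methanol triggers 1,2-migration of the electron-rich 4-alkoxyaryl group (trivalent thallium leaves as monovalent thallium), and HCl then closes acetal 6 onto the 2'-OH with loss of methanol and cleaves the MOM acetal while the benzyl ether survives, so the stereocentre of 6 disappears in the chromone.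

**Step 4**
Reactants: 7 3-[4-(benzyloxy)-3-methoxyphenyl]-7-hydroxy-4H-chromen-4-one
Product: 8 3-[4-(benzyloxy)-3-methoxyphenyl]-7-(methoxymethoxy)-4H-chromen-4-one
Conditions: MOMCl (1.3 equiv), K2CO3, acetone, rt
Reagents that add atoms: chloromethyl methyl ether (MOMCl), COCCl
Why: Williamson ether synthesis on the only free hydroxyl (the acidic 7-OH, pKa about 7) installs a MOM group that withstands hydrogenolysis, base and heat but leaves under mild acid.

**Step 5**
Reactants: 8 3-[4-(benzyloxy)-3-methoxyphenyl]-7-(methoxymethoxy)-4H-chromen-4-one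
Product: 9 3-(4-hydroxy-3-methoxyphenyl)-7-(methoxymethoxy)-4H-chromen-4-one
Conditions: H2 (1 atm), 10% Pd/C, EtOAc–THF, rt, stopped at one equivalent of H2
Reagents that add atoms: none
Why: Catalytic hydrogenolysis of the benzyl aryl ether is much faster than reduction of the chromone C2=C3 bond at 1 atm and the MOM acetal is inert, so only the 4'-OH is freed.

**Step 6**
Reactants: 9 3-(4-hydroxy-3-methoxyphenyl)-7-(methoxymethoxy)-4H-chromen-4-one; 10 3-chloro-3-methylbut-1-yne
Product: 11 3-{3-methoxy-4-[(2-methylbut-3-yn-2-yl)oxy]phenyl}-7-(methoxymethoxy)-4H-chromen-4-one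
Conditions: K2CO3, KI, CuI (5 mol%), acetone, reflux
Reagents that add atoms: none
Why: Copper-assisted propargylic substitution (a Williamson-type etherification through the ionised tertiary propargyl chloride) O-alkylates the only free phenol to give the 1,1-dimethylpropargyl aryl ether.

**Step 7**
Reactants: 11 3-{3-methoxy-4-[(2-methylbut-3-yn-2-yl)oxy]phenyl}-7-(methoxymethoxy)-4H-chromen-4-one
Product: 13 3-(8-methoxy-2,2-dimethyl-2H-chromen-6-yl)-7-(methoxymethoxy)-4H-chromen-4-one, via allenyl phenol 12 (not isolated)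
Conditions: PhNEt2, 190 °C, 3 h, N2
Reagents that add atoms: none
Why: The aromatic propargyl Claisen rearrangement ([3,3]) can only go to C5' because C3' carries the methoxy group, and allenyl phenol 12 then undergoes a [1,5]-hydrogen shift to an o-quinone methide and oxa-6π electrocyclisation to close ring D as the 2,2-dimethyl-2H-chromene.

**Step 8**
Reactants: 13 3-(8-methoxy-2,2-dimethyl-2H-chromen-6-yl)-7-(methoxymethoxy)-4H-chromen-4-one
Product: 14 7-hydroxy-3-(8-methoxy-2,2-dimethyl-2H-chromen-6-yl)-4H-chromen-4-one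
Conditions: 3 M aq HCl, MeOH–THF, 50 °C, 1–2 h (TLC control)
Reagents that add atoms: none
Why: Acid-catalysed acetal solvolysis (MOM deprotection) under dilute, mild conditions frees the 7-OH while the chromene olefin, the aryl methyl ether and the chromone are stable.

**Compound list**
1 | 1-(2,4-dihydroxyphenyl)ethan-1-one (2,4-dihydroxyacetophenone) | CC(=O)c1ccc(O)cc1O | starting material
2 | 1-[2-hydroxy-4-(methoxymethoxy)phenyl]ethan-1-one | CC(=O)c1ccc(OCOC)cc1O | intermediate
3 | 4-(benzyloxy)-3-methoxybenzaldehyde (O-benzylvanillin) | COc1cc(C=O)ccc1OCc1ccccc1 | starting material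
4 | 3-[4-(benzyloxy)-3-methoxyphenyl]-3-hydroxy-1-[2-hydroxy-4-(methoxymethoxy)phenyl]propan-1-one (racemic aldol adduct, not isolated) | COCOc1ccc(C(=O)CC(O)c2ccc(OCc3ccccc3)c(OC)c2)c(O)c1 | intermediate
5 | (E)-3-[4-(benzyloxy)-3-methoxyphenyl]-1-[2-hydroxy-4-(methoxymethoxy)phenyl]prop-2-en-1-one | COCOc1ccc(C(=O)/C=C/c2ccc(OCc3ccccc3)c(OC)c2)c(O)c1 | intermediate
6 | 2-[4-(benzyloxy)-3-methoxyphenyl]-1-[2-hydroxy-4-(methoxymethoxy)phenyl]-3,3-dimethoxypropan-1-one (racemic, not isolated) | COCOc1ccc(C(=O)C(c2ccc(OCc3ccccc3)c(OC)c2)C(OC)OC)c(O)c1 | intermediate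
7 | 3-[4-(benzyloxy)-3-methoxyphenyl]-7-hydroxy-4H-chromen-4-one | COc1cc(-c2coc3cc(O)ccc3c2=O)ccc1OCc1ccccc1 | intermediate
8 | 3-[4-(benzyloxy)-3-methoxyphenyl]-7-(methoxymethoxy)-4H-chromen-4-one | COCOc1ccc2c(c1)occ(-c1ccc(OCc3ccccc3)c(OC)c1)c2=O | intermediate
9 | 3-(4-hydroxy-3-methoxyphenyl)-7-(methoxymethoxy)-4H-chromen-4-one | COCOc1ccc2c(c1)occ(-c1ccc(O)c(OC)c1)c2=O | intermediate
10 | 3-chloro-3-methylbut-1-yne | CC(C)(Cl)C#C | starting material
11 | 3-{3-methoxy-4-[(2-methylbut-3-yn-2-yl)oxy]phenyl}-7-(methoxymethoxy)-4H-chromen-4-one | COCOc1ccc2c(c1)occ(-c1ccc(OC(C)(C)C#C)c(OC)c1)c2=O | intermediate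
12 | 3-[4-hydroxy-3-methoxy-5-(3-methylbuta-1,2-dien-1-yl)phenyl]-7-(methoxymethoxy)-4H-chromen-4-one (not isolated) | COCOc1ccc2c(c1)occ(-c1cc(OC)c(O)c(C=C=C(C)C)c1)c2=O | intermediate
13 | 3-(8-methoxy-2,2-dimethyl-2H-chromen-6-yl)-7-(methoxymethoxy)-4H-chromen-4-one | COCOc1ccc2c(c1)occ(-c1cc(OC)c3OC(C)(C)C=Cc3c1)c2=O | intermediate
14 | 7-hydroxy-3-(8-methoxy-2,2-dimethyl-2H-chromen-6-yl)-4H-chromen-4-one (achiral) | COc1cc(-c2coc3cc(O)ccc3c2=O)cc2c1OC(C)(C)C=C2 | target

**Step count and risks**
Total step count: 8. Longest linear sequence: 8 steps (1 to 14); aldehyde 3 and chloride 10 are bought.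

Three steps most likely to fail:

Step 3 (oxidative rearrangement). Aurone or flavone by-products and over-oxidation by trivalent thallium can lower the yield. The fallback replaces the 1,2-aryl shift by the 1,2-acyl shift of a chalcone epoxide and sets out from 2. O-Benzylation of the chelated 2-OH (BnBr, K2CO3, DMF, 60 °C) gives 1-[2-(benzyloxy)-4-(methoxymethoxy)phenyl]ethan-1-one F1. The same Claisen–Schmidt condensation with 3 (KOH, EtOH, rt) gives (E)-1-[2-(benzyloxy)-4-(methoxymethoxy)phenyl]-3-[4-(benzyloxy)-3-methoxyphenyl]prop-2-en-1-one F2. Nucleophilic Weitz–Scheffer epoxidation (30% H2O2, NaOH, MeOH–THF, 0 °C) gives racemic trans-[2-(benzyloxy)-4-(methoxymethoxy)phenyl]{3-[4-(benzyloxy)-3-methoxyphenyl]oxiran-2-yl}methanone F3. BF3·OEt2 (CH2Cl2, −20 to 0 °C, short contact so that the MOM ether is kept) opens the epoxide at the benzylic carbon and the aroyl group migrates, giving 2-[4-(benzyloxy)-3-methoxyphenyl]-3-[2-(benzyloxy)-4-(methoxymethoxy)phenyl]-3-oxopropanal F4. Hydrogenolysis (H2, Pd/C, EtOAc) removes both benzyl groups and the freed 2-OH closes onto the formyl group with loss of water. The fallback comes back to the route at 9, so steps 3 to 5 are bypassed.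

Step 6 (tertiary propargyl ether on a hindered guaiacol-type phenol). Elimination of 10 to the enyne or sluggish alkylation are the risks. The fallback builds ring D by carbonyl condensation instead of O-alkylation and Claisen rearrangement, and sets out from 9. Heating 9 with 3-methylbut-2-enal, PhB(OH)2 and catalytic propionic acid in toluene (reflux, Dean–Stark) forms the C–C bond ortho-specifically at C5' and gives 3-[8-methoxy-4-(2-methylprop-1-en-1-yl)-2-phenyl-4H-1,3,2-benzodioxaborinin-6-yl]-7-(methoxymethoxy)-4H-chromen-4-one F5. This fragments in the same pot to the o-quinone methide, which closes by oxa-6π electrocyclisation. The fallback comes back to the route at 13, so step 7 is bypassed.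

Step 5 (hydrogenolysis next to the chromone). Over-reduction of the C2=C3 bond to the isoflavanone or a stalled reaction are the risks. The fallback drops the orthogonal benzyl/MOM pair and differentiates the two phenols by acidity instead; it sets out from 7. Lewis-acid debenzylation (BCl3, pentamethylbenzene as cation scavenger, CH2Cl2, −78 °C; the methyl ether is kept) gives 7-hydroxy-3-(4-hydroxy-3-methoxyphenyl)-4H-chromen-4-one F6. Selective alkylation of the much more acidic 7-OH (MOMCl 1.05 equiv, K2CO3 1.1 equiv, acetone, 0 °C) then gives the 7-O-MOM ether. The fallback comes back to the route at 9, so steps 4 and 5 are bypassed.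

**Further compounds**
F1 | step 3 | 1-[2-(benzyloxy)-4-(methoxymethoxy)phenyl]ethan-1-one | CC(=O)c1ccc(OCOC)cc1OCc1ccccc1
F2 | step 3 | (E)-1-[2-(benzyloxy)-4-(methoxymethoxy)phenyl]-3-[4-(benzyloxy)-3-methoxyphenyl]prop-2-en-1-one | COCOc1ccc(C(=O)/C=C/c2ccc(OCc3ccccc3)c(OC)c2)c(OCc2ccccc2)c1
F3 | step 3 | trans-[2-(benzyloxy)-4-(methoxymethoxy)phenyl]{3-[4-(benzyloxy)-3-methoxyphenyl]oxiran-2-yl}methanone (racemic, one enantiomer drawn) | COCOc1ccc(C(=O)[C@@H]4O[C@H]4c2ccc(OCc3ccccc3)c(OC)c2)c(OCc2ccccc2)c1
F4 | step 3 | 2-[4-(benzyloxy)-3-methoxyphenyl]-3-[2-(benzyloxy)-4-(methoxymethoxy)phenyl]-3-oxopropanal (racemic) | COCOc1ccc(C(=O)C(C=O)c2ccc(OCc3ccccc3)c(OC)c2)c(OCc2ccccc2)c1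
F5 | step 6 | 3-[8-methoxy-4-(2-methylprop-1-en-1-yl)-2-phenyl-4H-1,3,2-benzodioxaborinin-6-yl]-7-(methoxymethoxy)-4H-chromen-4-one (racemic) | COCOc1ccc2c(c1)occ(-c1cc(OC)c3OB(c4ccccc4)OC(C=C(C)C)c3c1)c2=O
F6 | step 5 | 7-hydroxy-3-(4-hydroxy-3-methoxyphenyl)-4H-chromen-4-one | COc1cc(-c2coc3cc(O)ccc3c2=O)ccc1O
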